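All runs were computed for an exercise; scatter was added.

The product reads 0 % after 2.50 h in the ochre run and 0.6 % after 4.00 h in the violet run, later readings stand higher in both, and two chemists read those curves differently.

| setting | ochre | violet | flask |
|---|---|---|---|
| substrate | 0.050 M | 0.050 M | 0.050 M |
| precatalyst | 2.5 µM | 3.8 µM | 5.0 µM |
| remark | run made earlier | run made earlier |  |

| run | time / h | product / % | substrate / % |
|---|---|---|---|
| ochre | 0.833 | 0 | 98.8 |
| ochre | 2.50 | 0 | 100.0 |
| ochre | 4.00 | 1.0 | 99.2 |
| ochre | 6.00 | 1.5 | 98.5 |
| ochre | 10.0 | 3.1 | 96.7 |
| ochre | 12.0 | 3.0 | 96.8 |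
| violet | 2.00 | 1.4 | 99.9 |
| violet | 4.00 | 0.6 | 98.9 |
| violet | 6.00 | 1.4 | 98.3 |
| violet | 8.00 | 2.5 | 96.9 |
| violet | 10.0 | 3.4 | 95.7 |
| violet | 12.0 | 3.9 | 95.7 |

(each reading ± 0.5 percentage points)

- steps that have been proposed: substrate + enzyme -> product + enzyme; precatalyst <-> enzyme

- factor on the rate of making product when 5.0 % of the substrate are converted if precatalyst is charged twice over
- factor on the rate when 5.0 % of the substrate are converted if precatalyst is charged at 25 µM instead

The ramp chemist holds that the enzyme is still rising from the precatalyst throughout the runs. Product then grows as charge times time squared, and at fixed conversion the rate goes as the root of the charge, giving 1.41 and 2.24.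

The plateau chemist answers that from 6.00 h to 12.0 h the ramp asks for a factor of 4 in product. Ochre reads 2.00 and violet 2.79, both lower, although a scatter of 0.5 percentage points keeps this from being conclusive. On this view the enzyme levels off after a lag, the induction period, and the rate then holds steady while the substrate stays near its charge.

My own reckoning takes the plateau side. The violet line from 4.00 h to 12.0 h meets zero product at a lag of 2.55 h, a poor reading, since the ochre line gives less. The same line gives the working time, the hours at plateau rate needed to reach the conversion asked about, taken as inversely proportional to the charge: 9.21 h at the flask's charge. The conversion then falls at lag plus working time: 11.8 h, 7.15 h at double charge and 4.39 h at 25 µM. Multiplying the charge factor by the ratio of activated shares, one minus exp(−time/lag), I get 1.90 and 4.15.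

The forecast, 1.8 and 3.6, stands lower than mine, and it gives its ground: “The data can't exclude a slower, still-rising enzyme”.

The flask gives 1.85 and 3.76, higher than the ramp's 1.41 and 2.24, and so on the plateau side of the dispute.

substrate + enzyme → product + enzyme, rate k1*[substrate]*[enzyme]/(1 + ([substrate]/Km1) + ([substrate]/Ksi1)^2) (3.75 mM, 32.2 mM, k = 68200 L mol⁻¹ h⁻¹); precatalyst ⇌ enzyme (K = 0.520, k = 0.143 h⁻¹) The ramp view has the first hours: enzyme stands at 19.4 % of the catalyst charged after 2.00 h, 33.7 % after 10.0 h and 34.2 % after 20.0 h. The flask's rate 3.43 × 10⁻⁴ M h⁻¹ makes its working time 7.28 h, against 9.21 h read from violet, and with the conversion reached at 9.51 h this leaves a lag of 2.22 h. For the flask with twice the precatalyst, lag plus half the working time gives a time factor of 0.616, and that flask's simulated factor is 0.605.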